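Oak was charged with 3.00 M of partner against 2.00 M in larch, yet at 4.6 h the two stand at 0.331 M and 0.329 M of target, a gap smaller than the scatter of 0.004 M. So we open the books on the flasks and the questions put to them.

| setting | larch | birch | oak | ash | maple |
|---|---|---|---|---|---|
| substrate | 0.800 M | 0.480 M | 0.800 M | 0.400 M | 0.800 M |
| partner | 2.00 M | 1.68 M | 3.00 M | 2.00 M | 2.00 M |
| catalyst | 0.00400 M | 0.00400 M | 0.00400 M | 0.00400 M | 0.00400 M |
| time |  |  |  |  | 9.2 h |

| larch run: time / h | larch run: [target] / M | birch run: time / h | birch run: [target] / M | oak run: time / h | oak run: [target] / M | ash run: time / h | ash run: [target] / M |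
|---|---|---|---|---|---|---|---|
| 0.92 | 0.210 | 0.92 | 0.146 | 0.92 | 0.221 | 0.92 | 0.126 |
| 1.8 | 0.277 | 1.8 | 0.192 | 1.8 | 0.290 | 1.8 | 0.159 |
| 2.8 | 0.320 | 2.8 | 0.213 | 2.8 | 0.307 | 2.8 | 0.169 |
| 3.7 | 0.321 | 3.7 | 0.217 | 3.7 | 0.324 | 3.7 | 0.178 |
| 4.6 | 0.329 | 4.6 | 0.220 | 4.6 | 0.331 | 4.6 | 0.184 |

(readings scatter by 0.004 M)

- Overall: substrate + partner -> target, with catalyst as catalyst.
- Constant volume, constant temperature.
- What is held in complexes is read along with the free species.
- An order is taken over about fifteen percent of the charge, up and down.

- reaction order in [partner] at the outset, round the charge of the larch run, defined at two percent of the substrate turned into target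
- reaction order in [substrate] at the outset, round the charge of the larch run, defined at two percent of the substrate turned into target (one fixed amount of target, the same in the runs compared)
- target in the maple run at 9.2 h, as a share of the substrate charged

We keep the ledger on substrate, the limiting reagent by charge in larch, since c(substrate) starts at 0.800 M and c(partner) at 2.00 M. The first entry is the target read at 4.6 h, which is 0.329 M, or 41.1 % of the charge. The second entry is the unbooked balance, 0.471 M, and target readings cannot say where it stands. The overall equation, one partner per target, counts 1.67 M of partner against that balance in larch, so this arithmetic does not explain why the climb flattens.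

The first and last larch readings give 0.905 h. This is our fill time, the time constant of an exponential climb of target to its last reading. It marks the crossing in larch from a climbing target to readings that barely move. On that climb, larch reaches a quarter of its charge at 0.847 h. Maple has the larch charge and is asked at 9.2 h, which is 10.2 fill times, so we commit to the last larch reading as its share, 41.1 %.

The forecast says “The catalyst is dying, with a time constant of about 1 h”. It gives 0.12 for the order in partner, 0.68 for the order in substrate and 42.5 % for maple, a share above ours.

The flask gives 0.18, 0.70 and 41.7 %, so the forecast parts from it on the partner order, by a factor of 1.47.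

    catalyst + substrate ⇌ catalyst-substrate complex, settled at all times (0.5130 L mol⁻¹)
    catalyst + partner ⇌ catalyst-reagent complex, settled at all times (0.4950 L mol⁻¹)
    catalyst-substrate complex + catalyst-reagent complex → target + 2 catalyst (4.104 × 10⁵ L mol⁻¹ h⁻¹)
    2 partner → lost reagent (0.6912 L mol⁻¹ h⁻¹)
    target + partner → side product (0.6264 L mol⁻¹ h⁻¹)

Larch reaches its quarter at 0.796 h against our 0.847 h. Oak, from its own readings, has a fill time of 0.835 h, which puts its quarter at 0.774 h against the 0.750 h the flask gives. In maple, the balance that the target entry leaves open is partly target that went on to side product. With that conversion taken away, maple rises from 41.7 % to 67.0 %, a gain of 25 percentage points, and this gain is 43 % of what is missing.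

(The numbers in the tables were computed on assumed constants; noise was put on by code.)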